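The catalyst stands on both sides of step two, so it speeds that step both ways without moving its equilibrium. I freeze that equilibrium and bracket the target.

| setting | red | amber | grey | teal |
|---|---|---|---|---|
| substrate | 10 mM | 10 mM | 10 mM | 10 mM |
| coupling partner | 11.0 mM | 11.0 mM | 11.0 mM | 11.0 mM (fed, over 40.0 s) |
| catalyst | 100 µM | 100 µM | 100 µM | 100 µM |
| time | 50 s | 50 s |  | 50 s |
| remark | a closed flask charged with all of it at once and left for 50 s | plug flow through a tube for 50 s, no back-mixing | a single well-mixed tank run continuously and read at steady state, 50 s in it on average | all but coupling partner at the start; coupling partner goes in evenly over 40.0 s, the run ends at 50 s |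

    substrate + coupling partner → uncatalysed product (k1 = 0.0878 M⁻¹ s⁻¹)
    substrate + coupling partner + catalyst ⇌ catalyst + target (K2 = 46.2 M⁻¹, k2 = 1.36 × 10⁵ M⁻² s⁻¹)

- the stated concentrations are those of everything mixed, before any reaction; amounts are the same in each set-up
- the feed brings no volume worth counting
- run time (red): 50 s

* the set-up with the highest amount of target at the outlet or at the end, in percent of the substrate put in ("none" if the first two lie within 2 percentage points) (red / amber / grey / teal / none)
* amount of target at the outlet or at the end, in percent of the substrate put in, red
* amount of target at the outlet or at the end, in percent of the substrate put in, amber
* amount of target at the outlet or at the end, in percent of the substrate put in, grey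
* amount of target at the outlet or at the end, in percent of the substrate put in, teal

1. Ceiling. Let K be the equilibrium constant of step two and X the target concentration. Solving X = K(substrate − X)(coupling partner − X) from the charges gives 2.76 mM. The equilibrium ceiling, that target as a share of the charged substrate with step one ignored, is 27.6%.

2. Speed. Near equilibrium, step two relaxes in about 1.98 s. That is far shorter than the run of 50 s and shorter than the 10.0 s teal stands after its feed, so I put red, amber and teal on the equilibrium line at the end.

3. Leak. Step one removes substrate and coupling partner, and part of the target then runs back through step two. Let S be their free sum at equilibrium. Each unit of uncatalysed product lowers target by g = KS/(1 + KS) = 0.417.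

4. Floor. Holding the charged concentrations for the whole run overstates the leak at 4.83%, which gives a floor of 25.6% for red, amber and teal. Holding equilibrium concentrations instead gives a leak of 2.62% and a target of 26.5%, my figure for red and amber. For grey I claim the ceiling and no floor.

5. Choice. Each slice of amber lives the life of red, so they tie. Anything above them stays under the ceiling, 1.1 percentage points up, less than the margin of 2 points. I commit to none.

The forecast says none, with red 26.5%, amber 26.5%, grey 25.5% and teal 26.9%, noting “Red and amber are identical”. Its red and teal stand inside my bracket.

The simulation gives none: red 26.5%, amber 26.5%, grey 25.5%, teal 26.9%. Teal ends with 1.70% of uncatalysed product and red with 2.64%. The ceiling less g times these leaves 26.9% for teal and 26.5% for red, a gap of 0.39 points, smaller than the margin.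

Take teal with 27 mM of coupling partner. The ceiling rises to 50.4%, and the frozen leak, with g now 0.554, puts the mark at 47.7%. The computed flask gives 48.6%, with 3.30% of uncatalysed product.

All constants were set for the occasion; the rest is arithmetic.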